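0.980 is where our reckoning starts: it is the EjJi per litre in the violet run over that in the ochre run at 15 min, although violet was charged 1.50 times as much Ej.

| flask | Ej | Gu | remark | time |
|---|---|---|---|---|
| ochre | 0.50 M | 200 mM (held) | run made earlier |  |
| violet | 0.75 M | 200 mM (held) | run made earlier |  |
| flask | 1.0 M | 200 mM (held) |  | 15 min |

- ochre (time / min: EjJi / %): 2.00: 1.9; 5.00: 7.1; 10.0: 13.9; 15.0: 17.9
- violet (time / min: EjJi / %): 4.00: 4.5; 8.00: 8.6; 12.0: 11.2; 15.0: 11.7

(standard deviation of a reading: 0.5 percentage points)

- at the start none of Gu is in solution

1. the EjJi standing at 15 min, as a percentage of the Ej charged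
2. the change that raises the amount of EjJi at 15 min, in percent of the Ej charged most ("none" if none brings more than 2 percentage points) (epsilon / beta / none)
3. amount of EjJi at 15 min, in percent of the Ej charged, after epsilon

- epsilon: doubling the saturation concentration of Gu, all else as stated
- beta: doubling the transfer coefficient of Gu, all else as stated

Let us turn the question round. For the flask to keep ochre's 17.9 %, the fraction of the charge would have to hold as the charge grows, so that ratio would have to equal the ratio of the charges. But violet's fraction had already fallen to 11.7 %. We therefore read an apparent zero order in Ej: between ochre and violet the amount per litre holds within the scatter, and the fraction shrinks as the charge grows. Each run's fraction, scaled to the flask's charge, gives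

8.95 % from ochre and 8.77 % from violet, mean 8.86 %.

This mean is our carried share: the fraction of this flask's charge that the earlier runs leave as EjJi at 15 min. Epsilon doubles the saturation concentration of Gu; if the amount per litre follows the dissolved gas in proportion, our reckoning for epsilon is 17.7 %.

The forecast says 8.8 %, epsilon and 16 %, on the ground that “Product formed is therefore independent of Ej”.

The flask gives 8.59 %, a little below our carried share of 8.86 %. The best change is epsilon, worth 8.8 percentage points, more than the 3.6 points for beta, and it brings 17.3 %.

    Gu ⇌ Ji, rate k1*(csat - [Ji]) (kL = 0.200 min⁻¹)
    Ej + Ji → EjJi (k = 0.440 L mol⁻¹ min⁻¹)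
    Ej ⇌ Ty (K = 0.700, k = 0.0510 min⁻¹)
    Ej + EjJi → EjEjJi (k = 0.450 L mol⁻¹ min⁻¹)

The run without the loss of Ej + EjJi to EjEjJi stands at 28.8 % against 8.59 %, so that loss holds EjJi down by 20 points. It is a part of the story, 22 % of what is missing.

Take the same charge read at 6.0 min. As a rough estimate, we draw the mean pace as a straight line through violet's scaled reading at 8.00 min and the carried share at 15 min, and carry that line back to 6.0 min, which gives 5.21 %. The computed flask holds 5.15 %.

(The earlier runs and the new flask stem from a simulated flask from invented constants; scatter was added.)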